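**Strategy.** The cycloheptane is cut on both sides of its lactone edge. The two oxygen-bearing ring carbons that flank the CHMe–C(OH) unit (C9 and C5) become the aldehydes of a chiral succinaldehyde. The lactone carbinol carbon C6, the ring-fusion carbon C7 and the ring CH2 C8 are the γ-, β- and β-methylene carbons of one butenolide, i.e. two vinylogous donor sites. In one flask the cross-conjugated silyl dienolate of β-methylene-γ-butyrolactone adds through C8 to the less hindered aldehyde, the butenolide so formed is silylated to a 2-silyloxyfuran, and its C6 closes the seven-membered ring on the second aldehyde, setting C9, C5 and C6.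

Key step: step 8

Numbering used below: C1 = C(OH)(acyl); C2–C4 and C15 = butenoyl chain; C5 = CH–O-isobutyryl; C6 = CH–O (lactone); C7 = ring-fusion CH; C8 = CH2; C9 = CHOH; C10 = CHMe; C11, C12, C13 = lactone α-carbon, carbonyl carbon and exocyclic CH2.

Assumption: (R)-4-methyloxolan-2-one is taken as a purchasable building block.

Remark: the carbinol centre C2 carried from step 3 to step 13 is auxiliary (drawn S, as expected from a chair aldol transition state). It becomes the ketone in step 14, so its epimer would converge.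

Abbreviations: TBS = tert-butyldimethylsilyl; TES = triethylsilyl; LDA = LiN(iPr)2; PPTS = pyridinium p-toluenesulfonate; DMPU = N,N'-dimethylpropyleneurea; DMAP = 4-(dimethylamino)pyridine.

**Step 1**
Reactants: 1 (R)-4-methyloxolan-2-one
Product: 2 (3R,4S)-3-hydroxy-4-methyloxolan-2-one
Conditions: NaN(SiMe3)2, THF, −78 °C; 2-(benzenesulfonyl)-3-phenyloxaziridine, −78 °C; aq. NH4Cl
Reagents that add atoms: 2-(benzenesulfonyl)-3-phenyloxaziridine, O=S(=O)(N1OC1c1ccccc1)c1ccccc1
Why: Davis enolate hydroxylation, in which oxygen is transferred to the enolate face anti to the C4 methyl group (trans product); this centre is planarised again in step 3, so its configuration is not critical.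

**Step 2**
Reactants: 2 (3R,4S)-3-hydroxy-4-methyloxolan-2-one
Product: 3 (3R,4S)-3-[(2-methoxypropan-2-yl)oxy]-4-methyloxolan-2-one
Conditions: 2-methoxypropene, PPTS (cat.), CH2Cl2, 0 °C
Reagents that add atoms: 2-methoxypropene, C=C(C)OC
Why: acid-catalysed addition of the alcohol to the enol ether gives the mixed ketal, which masks the hydroxyl for enolate chemistry and later supplies the acetonide carbon; no stereocentre is touched.

**Step 3**
Reactants: 3 (3R,4S)-3-[(2-methoxypropan-2-yl)oxy]-4-methyloxolan-2-one; 4 (2E)-but-2-enal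
Product: 6 (4S,5R,9S)-2,2,9-trimethyl-4-[(1E)-prop-1-en-1-yl]-1,3,7-trioxaspiro[4.4]nonan-6-one, via aldol adduct 5 (not isolated)
Conditions: LDA (LiN(iPr)2), THF, −78 °C; 4, −78 °C; AcOH; crude: PPTS (cat.), 4 Å molecular sieves, CH2Cl2, rt
Reagents that add atoms: none
Why: lithium enolate aldol addition (1,2 to the enal) followed by acid-catalysed intramolecular transketalisation with loss of methanol; the aldehyde enters on the enolate face anti to the neighbouring methyl group, so the new quaternary carbon (C1) carries oxygen cis to the methyl group as the target requires, and the chair transition state of the ring-fixed enolate should give the (S)-carbinol.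

**Step 4**
Reactants: 6 (4S,5R,9S)-2,2,9-trimethyl-4-[(1E)-prop-1-en-1-yl]-1,3,7-trioxaspiro[4.4]nonan-6-one
Product: 7 (2S)-2-[(4S,5S)-4-(hydroxymethyl)-2,2-dimethyl-5-[(1E)-prop-1-en-1-yl]-1,3-dioxolan-4-yl]propan-1-ol
Conditions: LiAlH4, THF, 0 °C → rt; H2O, aq. NaOH work-up
Reagents that add atoms: none
Why: hydride reduction of the lactone to the 1,4-diol; the ketal and the alkene are inert and no stereocentre is affected.

**Step 5**
Reactants: 7 (2S)-2-[(4S,5S)-4-(hydroxymethyl)-2,2-dimethyl-5-[(1E)-prop-1-en-1-yl]-1,3-dioxolan-4-yl]propan-1-ol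
Product: 8 (4R,5S)-2,2-dimethyl-4-[(2R)-1-oxopropan-2-yl]-5-[(1E)-prop-1-en-1-yl]-1,3-dioxolane-4-carbaldehyde
Conditions: (COCl)2, DMSO, CH2Cl2, −78 °C; iPr2NEt, −78 → −30 °C; cold pH 7 buffer; used crude at once
Reagents that add atoms: none
Why: double Swern oxidation, in which both alkoxysulfonium ions form before base is added so that lactol and lactone formation from the 1,4-diol is avoided; the hindered base and low temperature should preserve the α-methyl centre (its descriptor changes only through CIP priorities).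

**Step 6**
Reactants: 9 4-methoxy-2-methylidene-4-oxobutanoic acid (monomethyl itaconate)
Product: 11 4-methylideneoxolan-2-one, via hydroxy ester 10 (not isolated)
Conditions: BH3·SMe2, THF, −10 °C → rt; MeOH; then TsOH·H2O (cat.), CH2Cl2, rt
Reagents that add atoms: none
Why: borane reduces the free carboxylic acid much faster than the ester or the electron-poor 1,1-disubstituted alkene, and the allylic alcohol lactonises under mild acid without moving the exocyclic double bond into conjugation.

**Step 7**
Reactants: 11 4-methylideneoxolan-2-one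
Product: 12 tert-butyl(dimethyl)[(4-methylidene-4,5-dihydrofuran-2-yl)oxy]silane
Conditions: LDA (LiN(iPr)2), THF, −78 °C; TBSCl, DMPU, −78 → 0 °C; pentane, filtration, distillation
Reagents that add atoms: tert-butyldimethylsilyl chloride (TBSCl), CC(C)(C)[Si](C)(C)Cl
Why: kinetic α-deprotonation of the β,γ-unsaturated lactone (its only acidic position) and O-silylation give the cross-conjugated silyl ketene acetal; acid-free handling is meant to prevent tautomerisation to the aromatic 4-methyl-2-silyloxyfuran.

**Step 8**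
Reactants: 8 (4R,5S)-2,2-dimethyl-4-[(2R)-1-oxopropan-2-yl]-5-[(1E)-prop-1-en-1-yl]-1,3-dioxolane-4-carbaldehyde; 12 tert-butyl(dimethyl)[(4-methylidene-4,5-dihydrofuran-2-yl)oxy]silane
Product: 15 tricyclic butenolide (cycloheptane fused at C6–C7 to a furan-2(5H)-one with C7=C11; C1/C2 acetonide; C9–OTBS; C5–OTES), via butenolide aldehyde 13 (not isolated), via silyloxyfuran 14 (not isolated)
Conditions: TBSOTf (0.2 equiv), 2,6-di-tert-butyl-4-methylpyridine (0.3 equiv), CH2Cl2, −78 °C; then iPr2NEt (1.2 equiv), TESOTf (1.3 equiv), −78 → −20 °C; aq. NaHCO3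
Reagents that add atoms: triethylsilyl trifluoromethanesulfonate (TESOTf), CC[Si](CC)(CC)OS(=O)(=O)C(F)(F)F
Why: Silyl-triflate-catalysed vinylogous Mukaiyama aldol addition of the methylene terminus (C8) of 12 to the silyl-activated C9 aldehyde gives butenolide 13 with the TBS group transferred to O9; TESOTf/iPr2NEt then turns the butenolide into the 2-triethylsilyloxyfuran 14, whose C6 adds to the TESOTf-activated C5 aldehyde in an intramolecular vinylogous Mukaiyama aldol reaction that leaves the TES group on O5. The closest known reaction types are the γ-selective vinylogous Mukaiyama aldol additions of cross-conjugated silyl dienolates and of 2-silyloxyfurans, and the silylative (silyl triflate/amine) cycloaldolisation of lactone aldehydes. Only the cycloheptane is closed, by a 7-(enolendo)-exo-trig attack of the furan carbon next to the tether on the aldehyde. C9 is set by Felkin–Anh addition anti to the quaternary dioxolane carbon beside the C10 methyl centre (OH and Me syn), C5 by a Cornforth-type arrangement with the aldehyde C=O anti to the C1–O bond (O5 trans to O1 on the ring), and C6 by the open synclinal transition state of silyloxyfuran additions, which gives the threo relationship between lactone oxygen and new carbinol. The step needs site selectivity between the two aldehydes, which the neopentyl, α-quaternary environment of the C5 aldehyde should secure by leaving only the C9 aldehyde open to the bulky silyl Lewis acid; it also needs C6 rather than C11 attack of the furan, which the intrinsic γ-preference of 2-silyloxyfurans should secure. The second aldehyde has no α-hydrogen, so the amine and silyl triflate of the second stage cannot enolise it.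

**Step 9**
Reactants: 15 tricyclic butenolide
Product: 16 cis-fused saturated γ-lactone (C7–H and C11H2; otherwise as 15)
Conditions: Cu(OAc)2·H2O (5 mol %), 1,2-bis(diphenylphosphino)benzene (5 mol %), (EtO)2MeSiH, tBuOH, toluene, rt
Reagents that add atoms: none
Why: copper hydride conjugate reduction of the butenolide, chemoselective over the isolated (E)-alkene; hydride is delivered to C7 on the butenolide face opposite to the carbocycle (the C5 side), which sets the cis ring fusion (H7 cis to H6).

**Step 10**
Reactants: 16 cis-fused saturated γ-lactone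
Product: 19 α-methylene lactone (C11=C13H2; C9–OTBS; C5–OTES; C1/C2 acetonide), via Mannich base 17 (not isolated), via ammonium iodide 18 (not isolated)
Conditions: LDA (LiN(iPr)2), THF, −78 °C; CH2=NMe2+ I−, −78 °C → rt; MeI, MeOH, rt; aq. NaHCO3, CH2Cl2
Reagents that add atoms: N,N-dimethylmethyleneiminium iodide (Eschenmoser's salt), C=[N+](C)C.[I-]
Why: lactone enolate Mannich reaction with Eschenmoser's salt, quaternisation and E1cB loss of trimethylamine (the standard α-methylenation of γ-lactones); every hydroxyl is silylated or ketalised and the C7 centre is not enolisable.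

**Step 11**
Reactants: 19 α-methylene lactone
Product: 20 C5 alcohol (C9–OTBS and C1/C2 acetonide retained)
Conditions: HF·pyridine, pyridine, THF, 0 °C
Reagents that add atoms: none
Why: buffered fluoride desilylation cleaves the triethylsilyl ether faster than the tert-butyldimethylsilyl ether and leaves the ketal, so only the C5 hydroxyl is freed.

**Step 12**
Reactants: 20 C5 alcohol
Product: 21 C5 2-methylpropanoate (C9–OTBS and C1/C2 acetonide retained)
Conditions: (iPrCO)2O, DMAP, Et3N, CH2Cl2, rt → 40 °C
Reagents that add atoms: 2-methylpropanoic anhydride (isobutyric anhydride), CC(C)C(=O)OC(=O)C(C)C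
Why: DMAP-catalysed acyl transfer to the only free hydroxyl; the C5–O bond is untouched, so its configuration is kept.

**Step 13**
Reactants: 21 C5 2-methylpropanoate
Product: 22 (3aS,5R,6S,7R,8S,8aR)-5,7-dihydroxy-7-[(1S,2E)-1-hydroxybut-2-en-1-yl]-6-methyl-3-methylidene-2-oxooctahydro-2H-cyclohepta[b]furan-8-yl 2-methylpropanoate
Conditions: camphorsulfonic acid (0.2 equiv), MeOH, rt → 40 °C
Reagents that add atoms: none
Why: acid-catalysed transketalisation of the isopropylidene ketal to methanol and methanolysis of the secondary TBS ether free the C1, C2 and C9 hydroxyls, while the hindered ester, the γ-lactone and the exocyclic acrylate should survive.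

**Step 14**
Reactants: 22 triol
Product: 23 (3aS,5R,6S,7S,8S,8aR)-7-[(2E)-but-2-enoyl]-5,7-dihydroxy-6-methyl-3-methylidene-2-oxooctahydro-2H-cyclohepta[b]furan-8-yl 2-methylpropanoate (CNP0123946.1)
Conditions: MnO2 (activated, excess), CH2Cl2, rt
Reagents that add atoms: none
Why: MnO2 oxidises only the allylic C2 carbinol (the saturated C9 alcohol and the tertiary C1 alcohol are inert), giving the (E)-enone and removing the auxiliary stereocentre.

**Compound list**

1 | (R)-4-methyloxolan-2-one | C[C@H]1COC(=O)C1 | starting material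
2 | (3R,4S)-3-hydroxy-4-methyloxolan-2-one | O1C[C@H](C)[C@@H](O)C1=O | intermediate
3 | (3R,4S)-3-[(2-methoxypropan-2-yl)oxy]-4-methyloxolan-2-one | O1C[C@H](C)[C@@H](OC(C)(C)OC)C1=O | intermediate
4 | (2E)-but-2-enal | C/C=C/C=O | starting material
5 | (3R,4S)-3-[(1S,2E)-1-hydroxybut-2-en-1-yl]-3-[(2-methoxypropan-2-yl)oxy]-4-methyloxolan-2-one (not isolated) | O1C[C@H](C)[C@@](OC(C)(C)OC)([C@@H](O)/C=C/C)C1=O | intermediate
6 | (4S,5R,9S)-2,2,9-trimethyl-4-[(1E)-prop-1-en-1-yl]-1,3,7-trioxaspiro[4.4]nonan-6-one | O1C[C@H](C)[C@]2(OC(C)(C)O[C@H]2/C=C/C)C1=O | intermediate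
7 | (2S)-2-[(4S,5S)-4-(hydroxymethyl)-2,2-dimethyl-5-[(1E)-prop-1-en-1-yl]-1,3-dioxolan-4-yl]propan-1-ol | OC[C@H](C)[C@@]1(CO)OC(C)(C)O[C@H]1/C=C/C | intermediate
8 | (4R,5S)-2,2-dimethyl-4-[(2R)-1-oxopropan-2-yl]-5-[(1E)-prop-1-en-1-yl]-1,3-dioxolane-4-carbaldehyde | O=C[C@H](C)[C@@]1(C=O)OC(C)(C)O[C@H]1/C=C/C | intermediate
9 | 4-methoxy-2-methylidene-4-oxobutanoic acid (monomethyl itaconate) | C=C(CC(=O)OC)C(=O)O | starting material
10 | methyl 3-(hydroxymethyl)but-3-enoate (not isolated) | C=C(CO)CC(=O)OC | intermediate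
11 | 4-methylideneoxolan-2-one | C=C1COC(=O)C1 | intermediate
12 | tert-butyl(dimethyl)[(4-methylidene-4,5-dihydrofuran-2-yl)oxy]silane | C=C1COC(O[Si](C)(C)C(C)(C)C)=C1 | intermediate
13 | butenolide aldehyde: furan-2(5H)-one carrying at its C4 the chain C8H2–C9H(OTBS)–C10H(CH3)–C1, where C1 is the dioxolane carbon bearing the C5 aldehyde; configurations as in 15 (not isolated) | O=C1C=C(CO1)C[C@@H](O[Si](C)(C)C(C)(C)C)[C@H](C)[C@@]2(C=O)OC(C)(C)O[C@H]2/C=C/C | intermediate
14 | 2-(triethylsilyloxy)furan carrying the same chain at its C4 (not isolated) | CC[Si](CC)(CC)Oc1cc(co1)C[C@@H](O[Si](C)(C)C(C)(C)C)[C@H](C)[C@@]2(C=O)OC(C)(C)O[C@H]2/C=C/C | intermediate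
15 | tricyclic butenolide: cycloheptane fused at C6–C7 to a furan-2(5H)-one (C7=C11), spiro C1/C2 isopropylidene dioxolane with (E)-prop-1-enyl on C2, C9–OTBS, C10–Me, C5–OTES; C1, C5, C6, C9, C10 as in the target, C2 (S) | O=C1O[C@@H]2C(=C1)C[C@@H](O[Si](C)(C)C(C)(C)C)[C@H](C)[C@]3(OC(C)(C)O[C@H]3/C=C/C)[C@H]2O[Si](CC)(CC)CC | intermediate
16 | cis-fused saturated γ-lactone (7,11-dihydro-15; H6 and H7 cis) | O=C1O[C@@H]2[C@H](C1)C[C@@H](O[Si](C)(C)C(C)(C)C)[C@H](C)[C@]3(OC(C)(C)O[C@H]3/C=C/C)[C@H]2O[Si](CC)(CC)CC | intermediate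
17 | Mannich base: 16 with CH2NMe2 on C11, on the convex face (not isolated) | CN(C)C[C@@H]1C(=O)O[C@@H]2[C@H]1C[C@@H](O[Si](C)(C)C(C)(C)C)[C@H](C)[C@]3(OC(C)(C)O[C@H]3/C=C/C)[C@H]2O[Si](CC)(CC)CC | intermediate
18 | trimethylammonium iodide of 17 (not isolated) | C[N+](C)(C)C[C@@H]1C(=O)O[C@@H]2[C@H]1C[C@@H](O[Si](C)(C)C(C)(C)C)[C@H](C)[C@]3(OC(C)(C)O[C@H]3/C=C/C)[C@H]2O[Si](CC)(CC)CC.[I-] | intermediate
19 | α-methylene lactone: C11=C13H2, C9–OTBS, C5–OTES, C1/C2 acetonide | C=C1C(=O)O[C@@H]2[C@H]1C[C@@H](O[Si](C)(C)C(C)(C)C)[C@H](C)[C@]3(OC(C)(C)O[C@H]3/C=C/C)[C@H]2O[Si](CC)(CC)CC | intermediate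
20 | C5 alcohol: 19 with free C5–OH | C=C1C(=O)O[C@@H]2[C@H]1C[C@@H](O[Si](C)(C)C(C)(C)C)[C@H](C)[C@]3(OC(C)(C)O[C@H]3/C=C/C)[C@H]2O | intermediate
21 | C5 2-methylpropanoate of 20 | C=C1C(=O)O[C@@H]2[C@H]1C[C@@H](O[Si](C)(C)C(C)(C)C)[C@H](C)[C@]3(OC(C)(C)O[C@H]3/C=C/C)[C@H]2OC(=O)C(C)C | intermediate
22 | (3aS,5R,6S,7R,8S,8aR)-5,7-dihydroxy-7-[(1S,2E)-1-hydroxybut-2-en-1-yl]-6-methyl-3-methylidene-2-oxooctahydro-2H-cyclohepta[b]furan-8-yl 2-methylpropanoate | C=C1C(=O)O[C@@H]2[C@H]1C[C@@H](O)[C@H](C)[C@@](O)([C@@H](O)/C=C/C)[C@H]2OC(=O)C(C)C | intermediate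
23 | (3aS,5R,6S,7S,8S,8aR)-7-[(2E)-but-2-enoyl]-5,7-dihydroxy-6-methyl-3-methylidene-2-oxooctahydro-2H-cyclohepta[b]furan-8-yl 2-methylpropanoate | C=C1C(=O)O[C@@H]2[C@H]1C[C@@H](O)[C@H](C)[C@@](O)(C(=O)/C=C/C)[C@H]2OC(=O)C(C)C | target

**Step count.** Total: 14 steps. Longest linear sequence: 12 steps (steps 1–5 and 8–14); steps 6–7 make the second fragment.

**Steps most likely to fail**

Step 8. The dienolate may add to the wrong aldehyde (wrong pairing of the two new bonds). Alternatively, the oxygen at C9 may engage the activated second aldehyde, so that a bridging ether forms in place of the C5–C6 bond. The fallback sets out from 7 and comes back at 13, and from there at 15. Compound 7 is silylated (TESCl, imidazole) to the bis(triethylsilyl) ether F1. A Swern reagent oxidises primary TES ethers directly and should take the less hindered one first, giving the mono-aldehyde F2, in which C5 is still a neopentyl CH2OTES. F2 and 12 under the first-stage conditions give the butenolide silyl ether F3 with no second aldehyde present. A second direct Swern oxidation of the remaining primary TES ether, which the secondary TBS ether survives, gives 13. Compound 13 is then cyclised to 15 with TESOTf/iPr2NEt in a separate flask.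

Step 7. Proton-mediated tautomerisation of the cross-conjugated silyl dienol ether to the aromatic 4-methyl-2-silyloxyfuran may occur, which would deliver C6 instead of C8 to the first aldehyde. The fallback sets out from 8 and comes back at 13. Horner–Wadsworth–Emmons reaction of purchasable 1-[(tert-butyldimethylsilyl)oxy]propan-2-one with triethyl phosphonoacetate gives ethyl (2E)-4-[(tert-butyldimethylsilyl)oxy]-3-methylbut-2-enoate F4. LDA removes a proton from the methyl group cis to the ester, and TBSCl gives the open-chain silyl dienolate F5, which cannot aromatise. F5 adds through its terminal CH2 to the C9 aldehyde of 8 (TBSOTf cat.) to give the (Z)-enoate aldehyde F6. HF·pyridine (1 equiv) removes the primary allylic silyl ether, and the γ-hydroxy (Z)-enoate lactonises to 13, which continues through the second stage of step 8.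

Step 3. Retro-aldol cleavage, competing conjugate addition to the enal, or hydrolysis of the mixed ketal instead of ring closure may occur. The fallback sets out from 3 and comes back at 5. The lithium enolate of 3 is C-acylated with (2E)-N-methoxy-N-methylbut-2-enamide to the β-keto lactone F7; the facial preference is the same and there is no retro-aldol pathway. Luche reduction (NaBH4, CeCl3·7H2O, MeOH, −78 °C), with hydride entering the cerium-chelated 1,3-dicarbonyl anti to the bulky ketal ether, should give 5, which is closed to 6 as in step 3.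

**Further compounds**

F1 | step 8 | bis(triethylsilyl) ether of 7 | CC[Si](CC)(CC)OC[C@H](C)[C@@]1(CO[Si](CC)(CC)CC)OC(C)(C)O[C@H]1/C=C/C
F2 | step 8 | (2R)-2-[(4S,5S)-2,2-dimethyl-5-[(1E)-prop-1-en-1-yl]-4-{[(triethylsilyl)oxy]methyl}-1,3-dioxolan-4-yl]propanal | O=C[C@H](C)[C@@]1(CO[Si](CC)(CC)CC)OC(C)(C)O[C@H]1/C=C/C
F3 | step 8 | butenolide silyl ether (13 with CH2OTES in place of the C5 aldehyde) | O=C1C=C(CO1)C[C@@H](O[Si](C)(C)C(C)(C)C)[C@H](C)[C@@]2(CO[Si](CC)(CC)CC)OC(C)(C)O[C@H]2/C=C/C
F4 | step 7 | ethyl (2E)-4-[(tert-butyldimethylsilyl)oxy]-3-methylbut-2-enoate | CCOC(=O)/C=C(\C)CO[Si](C)(C)C(C)(C)C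
F5 | step 7 | (1Z)-1-ethoxy-1-[(tert-butyldimethylsilyl)oxy]-3-{[(tert-butyldimethylsilyl)oxy]methyl}buta-1,3-diene | C=C(CO[Si](C)(C)C(C)(C)C)/C=C(\O[Si](C)(C)C(C)(C)C)OCC
F6 | step 7 | ethyl (2Z)-enoate aldehyde (open-chain precursor of 13 with CH2OTBS cis to the ester) | CCOC(=O)/C=C(\CO[Si](C)(C)C(C)(C)C)C[C@@H](O[Si](C)(C)C(C)(C)C)[C@H](C)[C@@]1(C=O)OC(C)(C)O[C@H]1/C=C/C
F7 | step 3 | (3R,4S)-3-[(2E)-but-2-enoyl]-3-[(2-methoxypropan-2-yl)oxy]-4-methyloxolan-2-one | O1C[C@H](C)[C@@](OC(C)(C)OC)(C(=O)/C=C/C)C1=O
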